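**Retrosynthetic overview**
1. Last events: the C8 ketone is unveiled from a dimethyl ketal, and the C3 ester is made from the ring diol and (2E,5R)-5-(angeloyloxy)hex-2-enoic acid (angelate formation, then cross-metathesis with acrylic acid).
2. The target is the all-equatorial isomer of a cis-decalin whose chair–chair form is locked by the C7 isopropenyl group, so C4 (enolisation) and the C3 and C9 carbinols (reversible hydride transfer) are set by equilibration.
3. Key disconnection: ring A (C1–C5, C10) by a Diels–Alder reaction between a ring B enone (C5=C10 as dienophile, C9 carbonyl, C8 masked as ketal, C7 isopropenyl) and (Z)-3-siloxypenta-1,3-diene (C1–C4, oxygen on C3, methyl on C4).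
4. Enabling feature: the ring A oxygen at C3 and the ring B oxygen at C9 stand 1,5 across C4–C5–C10, with the quaternary C5 β to C9. A C9 carbonyl therefore makes C5 electrophilic, a C3 siloxy group makes C4 nucleophilic, and the C7 stereocentre of ring B sends the diene to the opposite face.
5. Order of rings: ring B first (it is the benzene ring of 3,4-dimethoxyphenol, carried through a quinone monoketal, asymmetric isopropenylation and carbonyl transposition); ring A last.

Key step: step 5

Remark: the decalins are numbered as eremophilanes (ring A = C1–C5 and C10; ring B = C5–C10; C5 = methylated quaternary ring-fusion carbon, C10 = ring-fusion CH, C4 = CH–CH3, C3 = oxygenated carbon of ring A, C7 = carbon bearing the isopropenyl group, C8 and C9 = oxygenated carbons of ring B). β is the face of the C5 methyl group, α the opposite face.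

Step 1
Reactants: 1 3,4-dimethoxyphenol
Product: 2 3,4,4-trimethoxycyclohexa-2,5-dien-1-one
Conditions: PhI(OAc)2, MeOH, 0 °C
Reagents that add atoms: methanol, CO
Why: Oxidative dearomatisation of a para-alkoxyphenol by trivalent iodine (quinone monoketal formation), methanol trapping the methoxy-bearing para carbon; no stereocentre is formed.

Step 2
Reactants: 2 3,4,4-trimethoxycyclohexa-2,5-dien-1-one; 3 4,4,5,5-tetramethyl-2-(prop-1-en-2-yl)-1,3,2-dioxaborolane
Product: 4 (5R)-3,4,4-trimethoxy-5-(prop-1-en-2-yl)cyclohex-2-en-1-one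
Conditions: [RhCl(C2H4)2]2 (3 mol%), (R)-BINAP (7 mol%), K3PO4 (0.5 equiv), dioxane/H2O 10:1, 40 °C
Reagents that add atoms: none
Why: Hayashi–Miyaura asymmetric 1,4-addition of an alkenylboron reagent with a monovalent rhodium catalyst: the isopropenyl–rhodium species adds only to the unsubstituted enone arm (the methoxy-bearing arm is a deactivated vinylogous ester), and the (R)-BINAP ligand selects the enone face to set the single stereocentre as 5R (the future C7).

Step 3
Reactants: 4 (5R)-3,4,4-trimethoxy-5-(prop-1-en-2-yl)cyclohex-2-en-1-one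
Product: 6 (5R)-6,6-dimethoxy-3-methyl-5-(prop-1-en-2-yl)cyclohex-2-en-1-one, via carbinol 5 (not isolated)
Conditions: MeLi, THF, −78 °C; then 1 M HCl, 0 °C
Reagents that add atoms: methyllithium, [Li]C; water, O
Why: Stork–Danheiser alkylative 1,3-carbonyl transposition: 1,2-addition of methyllithium to the vinylogous ester and dilute-acid hydrolysis of the enol-ether carbinol move the carbonyl next to the ketal carbon and put the methyl on the β-carbon, while the existing stereocentre is untouched and the resulting α-keto ketal resists the dilute acid.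

Step 4
Reactants: 7 pent-1-en-3-one
Product: 8 (Z)-tert-butyldimethyl(penta-1,3-dien-3-yloxy)silane
Conditions: TBSOTf, Et3N, Et2O, 0 °C
Reagents that add atoms: tert-butyldimethylsilyl trifluoromethanesulfonate, CC(C)(C)[Si](C)(C)OS(=O)(=O)C(F)(F)F
Why: Soft enolisation of the ethyl ketone (silyl enol ether formation) gives the cross-conjugated 2-siloxydiene, the Z enol ether placing the methyl on the outside of the s-cis diene.

Step 5
Reactants: 6 (5R)-6,6-dimethoxy-3-methyl-5-(prop-1-en-2-yl)cyclohex-2-en-1-one; 8 (Z)-tert-butyldimethyl(penta-1,3-dien-3-yloxy)silane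
Product: 9 3-(tert-butyldimethylsilyloxy)-8,8-dimethoxy-10βH-eremophila-2,11-dien-9-one (5β-methyl; 7β-isopropenyl; mixture of C4 epimers)
Conditions: 8 (2 equiv), HN(SO2CF3)2 (10 mol%), CH2Cl2, −78 → −30 °C; Et3N quench
Reagents that add atoms: none
Why: The silyl triflimide formed in the flask from HN(SO2CF3)2 and 8 activates the C9 carbonyl of 6; C4 of the siloxydiene (its nucleophilic terminus) bonds to the β-carbon C5 and C1 then closes onto the α-carbon C10 in a strongly asynchronous, suprafacial [4+2] cycloaddition that regenerates the silyl enol ether at C2=C3. The closest known reaction type is the triflimide- or aluminium-halide-promoted Diels–Alder reaction of hindered 2-siloxydienes with β,β-disubstituted cyclohexenones, which builds quaternary carbons. Ring A is closed in the intermolecular [4+2] mode (bonds C4–C5 and C1–C10), which makes the ring fusion cis by necessity. C5 and C10 are controlled by the C7 stereocentre: the diene adds to the enone face anti to the pseudo-equatorial isopropenyl group (axial attack at C5), which places the C5 methyl cis to the isopropenyl group, whereas C4 depends on the endo/exo mode and need not be controlled because step 6 equilibrates it. The step needs "para" regiochemistry and survival of the ketal and the isopropenyl group: the first is secured by the matched polarisation (siloxy group at C3, carbonyl at C9), the second by the low temperature and by the fact that ionising the ketal would put a cation next to the activated carbonyl.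

Step 6
Reactants: 9 3-(tert-butyldimethylsilyloxy)-8,8-dimethoxy-10βH-eremophila-2,11-dien-9-one (C4 epimers)
Product: 11 8,8-dimethoxy-10βH-eremophil-11-ene-3,9-dione (4β-methyl; 5β-methyl; 7β-isopropenyl), via 4-epi-diketone 10 (not isolated)
Conditions: Bu4NF, AcOH, THF, 0 °C; then NaOMe (0.2 equiv), MeOH, rt
Reagents that add atoms: none
Why: Fluoride cleavage of the silyl enol ether unveils the C3 ketone and methoxide-catalysed enolisation (epimerisation under thermodynamic control) funnels both C4 epimers into the equatorial 4β-methyl compound, because an axial 4α-methyl would be 1,3-diaxial to the C10–C9 bond in the chair–chair form fixed by the equatorial isopropenyl group; C10 stays cis since the trans-fused isomer would force the isopropenyl group syn-axial to the C5 methyl.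

Step 7
Reactants: 11 8,8-dimethoxy-10βH-eremophil-11-ene-3,9-dione
Product: 12 8,8-dimethoxy-10βH-eremophil-11-ene-3α,9β-diol (4β,5β-dimethyl; 7β-isopropenyl)
Conditions: Al(OiPr)3 (0.5 equiv), iPrOH, acetone (5 mol%), 82 °C
Reagents that add atoms: none
Why: Meerwein–Ponndorf–Verley reduction run under equilibrating conditions (the trace of acetone keeps the Oppenauer back-reaction alive) should give the thermodynamically preferred carbinols, equatorial 3α-OH (the axial epimer is syn-axial to the C5 methyl) and equatorial 9β-OH (the axial epimer is syn-axial to the C5–C4 bond), while the alkenes and the ketal are inert to the aluminium alkoxide.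

Step 8
Reactants: 13 (R)-pent-4-en-2-ol; 14 angelic acid, (Z)-2-methylbut-2-enoic acid
Product: 16 (R)-pent-4-en-2-yl (Z)-2-methylbut-2-enoate, via mixed anhydride 15 (not isolated)
Conditions: 14, 2,4,6-Cl3C6H2COCl, Et3N, toluene, rt; then 13, 80 °C
Reagents that add atoms: none
Why: Yamaguchi-type mixed-anhydride esterification without a nucleophilic catalyst, the mode in which angelates form without Z-to-E isomerisation; the carbinol centre of 13 is retained because only the acyl–oxygen bond is made.

Step 9
Reactants: 16 (R)-pent-4-en-2-yl (Z)-2-methylbut-2-enoate; 17 acrylic acid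
Product: 18 (2E,5R)-5-{[(2Z)-2-methylbut-2-enoyl]oxy}hex-2-enoic acid
Conditions: 17 (3 equiv), second-generation Hoveyda–Grubbs catalyst (5 mol%), CH2Cl2, 40 °C
Reagents that add atoms: none
Why: Olefin cross-metathesis of a terminal alkene with acrylic acid is E-selective, and the electron-poor trisubstituted angelate alkene is not a metathesis substrate.

Step 10
Reactants: 12 8,8-dimethoxy-10βH-eremophil-11-ene-3α,9β-diol; 18 (2E,5R)-5-{[(2Z)-2-methylbut-2-enoyl]oxy}hex-2-enoic acid
Product: 20 3α-ester of 12 with acid 18 (9β-hydroxy-8,8-dimethoxy-10βH-eremophil-11-en-3α-yl ester), via O-acylisourea 19 (not isolated)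
Conditions: 18 (1.0 equiv), N,N'-diisopropylcarbodiimide (1.1 equiv), DMAP (0.1 equiv), CH2Cl2, 0 °C
Reagents that add atoms: none
Why: Steglich esterification should acylate the equatorial C3 hydroxyl in preference to the C9 hydroxyl, which is flanked by the quaternary ketal carbon and the ring-fusion carbon, and the mild, cold conditions avoid deconjugation of the enoate and isomerisation of the angelate.

Step 11
Reactants: 20 3α-ester of 12 with acid 18
Product: 21 target, 3α-[(2E,5R)-5-{[(2Z)-2-methylbut-2-enoyl]oxy}hex-2-enoyloxy]-9β-hydroxy-10βH-eremophil-11-en-8-one (4β,5β-dimethyl; 7β-isopropenyl)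
Conditions: pyridinium p-toluenesulfonate (0.3 equiv), acetone/H2O 20:1, 40 °C
Reagents that add atoms: water, O
Why: Mild acid-catalysed ketal hydrolysis unveils the C8 ketone as the last event, so the α-ketol and the β,γ-unsaturated ketone meet no further reagent, and C7 and C9 already hold their equatorial, thermodynamically preferred configurations.

**Compound list**
1 | 3,4-dimethoxyphenol | COc1ccc(O)cc1OC | starting material
2 | 3,4,4-trimethoxycyclohexa-2,5-dien-1-one | COC1=CC(=O)C=CC1(OC)OC | intermediate
3 | 4,4,5,5-tetramethyl-2-(prop-1-en-2-yl)-1,3,2-dioxaborolane | C=C(C)B1OC(C)(C)C(C)(C)O1 | starting material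
4 | (5R)-3,4,4-trimethoxy-5-(prop-1-en-2-yl)cyclohex-2-en-1-one | C=C(C)[C@H]1CC(=O)C=C(OC)C1(OC)OC | intermediate
5 | (5R)-3,4,4-trimethoxy-1-methyl-5-(prop-1-en-2-yl)cyclohex-2-en-1-ol (lithium alkoxide in the flask; C1 epimers) | C=C(C)[C@H]1CC(C)(O)C=C(OC)C1(OC)OC | intermediate (not isolated)
6 | (5R)-6,6-dimethoxy-3-methyl-5-(prop-1-en-2-yl)cyclohex-2-en-1-one | C=C(C)[C@H]1CC(C)=CC(=O)C1(OC)OC | intermediate
7 | pent-1-en-3-one | C=CC(=O)CC | starting material
8 | (Z)-tert-butyldimethyl(penta-1,3-dien-3-yloxy)silane | C=C/C(O[Si](C)(C)C(C)(C)C)=C/C | intermediate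
9 | 3-(tert-butyldimethylsilyloxy)-8,8-dimethoxy-10βH-eremophila-2,11-dien-9-one (5β-methyl; 7β-isopropenyl; C4 epimers, C4 left undefined) | C=C(C)[C@H]1C[C@@]2(C)[C@H](CC=C(O[Si](C)(C)C(C)(C)C)C2C)C(=O)C1(OC)OC | intermediate
10 | 8,8-dimethoxy-10βH-eremophil-11-ene-3,9-dione, 4α-methyl epimer (5β-methyl; 7β-isopropenyl) | C=C(C)[C@H]1C[C@@]2(C)[C@H](CCC(=O)[C@H]2C)C(=O)C1(OC)OC | intermediate (not isolated)
11 | 8,8-dimethoxy-10βH-eremophil-11-ene-3,9-dione (4β,5β-dimethyl; 7β-isopropenyl) | C=C(C)[C@H]1C[C@@]2(C)[C@H](CCC(=O)[C@@H]2C)C(=O)C1(OC)OC | intermediate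
12 | 8,8-dimethoxy-10βH-eremophil-11-ene-3α,9β-diol (4β,5β-dimethyl; 7β-isopropenyl) | C=C(C)[C@H]1C[C@@]2(C)[C@H](CC[C@@H](O)[C@@H]2C)[C@@H](O)C1(OC)OC | intermediate
13 | (R)-pent-4-en-2-ol | C=CC[C@@H](C)O | starting material
14 | angelic acid, (Z)-2-methylbut-2-enoic acid | C/C=C(/C)C(=O)O | starting material
15 | (Z)-2-methylbut-2-enoic 2,4,6-trichlorobenzoic anhydride | C/C=C(/C)C(=O)OC(=O)c1c(Cl)cc(Cl)cc1Cl | intermediate (not isolated)
16 | (R)-pent-4-en-2-yl (Z)-2-methylbut-2-enoate | C=CC[C@@H](C)OC(=O)/C(C)=C\C | intermediate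
17 | acrylic acid | C=CC(=O)O | starting material
18 | (2E,5R)-5-{[(2Z)-2-methylbut-2-enoyl]oxy}hex-2-enoic acid | OC(=O)/C=C/C[C@@H](C)OC(=O)/C(C)=C\C | intermediate
19 | O-acylisourea of 18 with N,N'-diisopropylcarbodiimide | CC(C)N=C(NC(C)C)OC(=O)/C=C/C[C@@H](C)OC(=O)/C(C)=C\C | intermediate (not isolated)
20 | 9β-hydroxy-8,8-dimethoxy-10βH-eremophil-11-en-3α-yl (2E,5R)-5-{[(2Z)-2-methylbut-2-enoyl]oxy}hex-2-enoate | C=C(C)[C@H]1C[C@@]2(C)[C@H](CC[C@@H](OC(=O)/C=C/C[C@@H](C)OC(=O)/C(C)=C\C)[C@@H]2C)[C@@H](O)C1(OC)OC | intermediate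
21 | CNP0210874.1, 9β-hydroxy-8-oxo-10βH-eremophil-11-en-3α-yl (2E,5R)-5-{[(2Z)-2-methylbut-2-enoyl]oxy}hex-2-enoate | C=C(C)[C@H]1C[C@@]2(C)[C@H](CC[C@@H](OC(=O)/C=C/C[C@@H](C)OC(=O)/C(C)=C\C)[C@@H]2C)[C@@H](O)C1=O | target

**Totals**
Total step count: 11. Longest linear sequence: 8 steps (1, 2, 3, 5, 6, 7, 10, 11).

**Steps most likely to fail**

Step 5. What may go wrong: ionisation of the ketal or cation chemistry at the isopropenyl group under the strong silyl Lewis acid, or stalling after the first C–C bond at the hindered β-carbon. The fallback sets out from 6 (with 7) and comes back at 11; ring A is still the last ring closed, but by two Michael additions under base. Because C8 is a ketal, 6 can only enolise toward its γ-positions. KOtBu (tBuOH/THF, 0 °C) should give the extended dienolate, which adds through its α-carbon (C10) to ethyl vinyl ketone 7 and reconjugates to (5R)-6,6-dimethoxy-3-methyl-2-(3-oxopentyl)-5-(prop-1-en-2-yl)cyclohex-2-en-1-one F1. Warming F1 with Cs2CO3 in MeCN should close ring A by intramolecular Michael addition of the ethyl-ketone enolate carbon (C4) to C5. The reversible closure delivers the thermodynamic diketone 11 (its epimer 10 equilibrates under the same base). The competing aldol at C9 is disfavoured by the flanking ketal.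

Step 2. What may go wrong: slow carbometalation at the β-carbon next to the quaternary ketal carbon, low enantioselectivity, or loss of methanol with aromatisation. The fallback sets out from 2 and comes back at 20. It gives up asymmetric catalysis and takes the absolute configuration from the enantiopure side-chain acid.
- Isopropenylmagnesium bromide with CuBr·SMe2 (10 mol%) and Me3SiCl (THF, −78 °C) adds to 2 to give 4 as the racemate, that is together with (5S)-3,4,4-trimethoxy-5-(prop-1-en-2-yl)cyclohex-2-en-1-one F2.
- The racemate is carried through steps 3, 5, 6 and 7 unchanged, since every later centre is set relative to C7. This produces, beside 5, 6, 9, 10, 11 and 12, the enantiomer of carbinol 5 F3 (not isolated), the enantiomer of enone 6 F4, the enantiomer of cycloadduct 9 F5, the enantiomer of 4-epi-diketone 10 F6 (not isolated), the enantiomer of diketone 11 F7 and the enantiomer of diol 12 F8.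
- Esterification of the racemic diol with enantiopure 18 as in step 10 gives 20 and the diastereomeric ester of the enantiomeric decalin F9, which are separated by chromatography.

Step 7. What may go wrong: incomplete equilibration at the hindered C9 carbinol (the kinetically formed axial alcohol persists), or alkoxide-induced retro-Michael opening of ring A. The fallback sets out from 11 and comes back at 21. It uses kinetic reduction followed by two SN2 inversions.
- LiBH(sBu)3 (THF, −78 → 0 °C) attacks both ketones from the open faces to give the diaxial 8,8-dimethoxy-10βH-eremophil-11-ene-3β,9α-diol F10.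
- Mitsunobu esterification with 18 (PPh3, diisopropyl azodicarboxylate, toluene, 0 °C) inverts only the accessible C3 carbinol, giving the 9-epimer of ester 20 F11.
- Ketal hydrolysis as in step 11 gives the 9-epimer of the target F12.
- The C9 carbinol, now α to the ketone, is converted with (CF3SO2)2O and pyridine (CH2Cl2, −20 °C) into the 9α-triflate F13. Bu4NNO2 (DMF, rt) displaces the triflate from the convex β-face to give the 9β-nitrite ester F14 (not isolated), which hydrolyses on aqueous work-up to 21.

Further compounds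
F1 | step 5 | (5R)-6,6-dimethoxy-3-methyl-2-(3-oxopentyl)-5-(prop-1-en-2-yl)cyclohex-2-en-1-one | C=C(C)[C@H]1CC(C)=C(CCC(=O)CC)C(=O)C1(OC)OC
F2 | step 2 | (5S)-3,4,4-trimethoxy-5-(prop-1-en-2-yl)cyclohex-2-en-1-one (enantiomer of 4) | C=C(C)[C@@H]1CC(=O)C=C(OC)C1(OC)OC
F3 | step 2 | (5S)-3,4,4-trimethoxy-1-methyl-5-(prop-1-en-2-yl)cyclohex-2-en-1-ol (enantiomer of 5, not isolated) | C=C(C)[C@@H]1CC(C)(O)C=C(OC)C1(OC)OC
F4 | step 2 | (5S)-6,6-dimethoxy-3-methyl-5-(prop-1-en-2-yl)cyclohex-2-en-1-one (enantiomer of 6) | C=C(C)[C@@H]1CC(C)=CC(=O)C1(OC)OC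
F5 | step 2 | enantiomer of cycloadduct 9 (C4 epimers) | C=C(C)[C@@H]1C[C@]2(C)[C@@H](CC=C(O[Si](C)(C)C(C)(C)C)C2C)C(=O)C1(OC)OC
F6 | step 2 | enantiomer of 4-epi-diketone 10 (not isolated) | C=C(C)[C@@H]1C[C@]2(C)[C@@H](CCC(=O)[C@@H]2C)C(=O)C1(OC)OC
F7 | step 2 | enantiomer of diketone 11 | C=C(C)[C@@H]1C[C@]2(C)[C@@H](CCC(=O)[C@H]2C)C(=O)C1(OC)OC
F8 | step 2 | enantiomer of diol 12 | C=C(C)[C@@H]1C[C@]2(C)[C@@H](CC[C@H](O)[C@H]2C)[C@H](O)C1(OC)OC
F9 | step 2 | diastereomer of 20 (enantiomeric decalin, same (R)-configured side chain) | C=C(C)[C@@H]1C[C@]2(C)[C@@H](CC[C@H](OC(=O)/C=C/C[C@@H](C)OC(=O)/C(C)=C\C)[C@H]2C)[C@H](O)C1(OC)OC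
F10 | step 7 | 8,8-dimethoxy-10βH-eremophil-11-ene-3β,9α-diol (4β,5β-dimethyl; 7β-isopropenyl) | C=C(C)[C@H]1C[C@@]2(C)[C@H](CC[C@H](O)[C@@H]2C)[C@H](O)C1(OC)OC
F11 | step 7 | 9-epimer of ester 20 (9α-hydroxy) | C=C(C)[C@H]1C[C@@]2(C)[C@H](CC[C@@H](OC(=O)/C=C/C[C@@H](C)OC(=O)/C(C)=C\C)[C@@H]2C)[C@H](O)C1(OC)OC
F12 | step 7 | 9-epimer of target 21 (9α-hydroxy) | C=C(C)[C@H]1C[C@@]2(C)[C@H](CC[C@@H](OC(=O)/C=C/C[C@@H](C)OC(=O)/C(C)=C\C)[C@@H]2C)[C@H](O)C1=O
F13 | step 7 | 9α-trifluoromethanesulfonate of F12 | C=C(C)[C@H]1C[C@@]2(C)[C@H](CC[C@@H](OC(=O)/C=C/C[C@@H](C)OC(=O)/C(C)=C\C)[C@@H]2C)[C@H](OS(=O)(=O)C(F)(F)F)C1=O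
F14 | step 7 | 9β-nitrite ester of 21 (not isolated) | C=C(C)[C@H]1C[C@@]2(C)[C@H](CC[C@@H](OC(=O)/C=C/C[C@@H](C)OC(=O)/C(C)=C\C)[C@@H]2C)[C@@H](ON=O)C1=O
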